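The oxolane is cut into formaldehyde (ring O1 and C5H2) and a three-carbon 1,3-zwitterion: benzylic C2, made electrophilic by its guaiacyl donor, and C4, made nucleophilic by two carbonyl groups. The precursor is therefore a donor–acceptor cyclopropane built from C2, C3 and C4 and fused to a γ-lactone that ties the C3 CH2O arm to one acceptor on C4. A Lewis-acid [3+2] cycloaddition with formaldehyde forms O1–C2, with inversion, and C4–C5 in one operation and gives a cis-fused bicyclic lactone that locks the 3,4-cis relation. The lactone carbonyl then becomes the carbinol carbon and the second acceptor is removed.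

Key step: step 7

Assumption: the sense of induction of the chiral dirhodium catalyst in step 6 is to be confirmed on the first run; the complex is used as the enantiomer that delivers the drawn configuration.

Step 1
Reactants: 1 vanillin
Product: 2 4-(allyloxy)-3-methoxybenzaldehyde
Conditions: allyl bromide, K2CO3, DMF, 23 °C
Reagents that add atoms: allyl bromide, C=CCBr
Why: Williamson etherification of the phenoxide installs the allyl ether, the only phenol protecting group of the route, which tolerates Lewis acid, hot wet DMSO and organolithium reagents and is removed at the end under neutral palladium catalysis.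

Step 2
Reactants: 2 4-(allyloxy)-3-methoxybenzaldehyde
Product: 3 methyl (Z)-3-[4-(allyloxy)-3-methoxyphenyl]prop-2-enoate
Conditions: methyl bis(2,2,2-trifluoroethyl)phosphonoacetate, KN(SiMe3)2, 18-crown-6, THF, −78 °C
Reagents that add atoms: methyl bis(2,2,2-trifluoroethyl)phosphonoacetate, COC(=O)CP(=O)(OCC(F)(F)F)OCC(F)(F)F
Why: Still–Gennari olefination, in which the electron-poor phosphonate makes elimination from the kinetic adduct fast, so the Z-enoate should be the main isomer.

Step 3
Reactants: 3 methyl (Z)-3-[4-(allyloxy)-3-methoxyphenyl]prop-2-enoate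
Product: 4 (Z)-3-[4-(allyloxy)-3-methoxyphenyl]prop-2-en-1-ol
Conditions: i-Bu2AlH (2.5 equiv), CH2Cl2, −78 °C; Rochelle salt work-up
Reagents that add atoms: none
Why: 1,2-reduction of the enoate by the aluminium hydride at low temperature should give the allylic alcohol without touching the Z double bond or the allyl ether.

Step 4
Reactants: 4 (Z)-3-[4-(allyloxy)-3-methoxyphenyl]prop-2-en-1-ol
Product: 5 methyl (Z)-3-[4-(allyloxy)-3-methoxyphenyl]prop-2-en-1-yl propanedioate
Conditions: methyl malonyl chloride, pyridine, CH2Cl2, 0 °C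
Reagents that add atoms: methyl malonyl chloride (methyl 3-chloro-3-oxopropanoate), COC(=O)CC(Cl)=O
Why: acylation of the primary allylic alcohol by the acid chloride under pyridine buffering, mild enough to avoid ketene formation and isomerisation of the Z-cinnamyl system.

Step 5
Reactants: 5 methyl (Z)-3-[4-(allyloxy)-3-methoxyphenyl]prop-2-en-1-yl propanedioate
Product: 6 methyl (Z)-3-[4-(allyloxy)-3-methoxyphenyl]prop-2-en-1-yl 2-diazopropanedioate
Conditions: 4-acetamidobenzenesulfonyl azide, Et3N, MeCN, 0 → 23 °C
Reagents that add atoms: 4-acetamidobenzenesulfonyl azide, CC(=O)Nc1ccc(cc1)S(=O)(=O)N=[N+]=[N-]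
Why: Regitz diazo transfer to the doubly activated methylene of the malonate.

Step 6
Reactants: 6 methyl (Z)-3-[4-(allyloxy)-3-methoxyphenyl]prop-2-en-1-yl 2-diazopropanedioate
Product: 7 methyl (1S,5R,6R)-6-[4-(allyloxy)-3-methoxyphenyl]-2-oxo-3-oxabicyclo[3.1.0]hexane-1-carboxylate (aryl endo, cis to C4H2)
Conditions: Rh2(NTTL)4 (dirhodium tetrakis[N-(1,8-naphthaloyl)-tert-leucinate], 1 mol %, using the enantiomer that gives (1S,5R,6R)-7), CH2Cl2, 40 °C, slow addition of 6
Reagents that add atoms: none
Why: dirhodium carbene formation and concerted intramolecular cyclopropanation of the tethered alkene, in which retention of the Z geometry places the aryl group cis to the lactone CH2 and the chiral carboxylate ligands select the alkene face, so C1, C5 and C6 are set together (enantiomeric purity to be raised by recrystallisation if needed).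

Step 7
Reactants: 7 methyl (1S,5R,6R)-6-[4-(allyloxy)-3-methoxyphenyl]-2-oxo-3-oxabicyclo[3.1.0]hexane-1-carboxylate
Product: 8 methyl (1R,5R,6S)-6-[4-(allyloxy)-3-methoxyphenyl]-2-oxo-3,7-dioxabicyclo[3.3.0]octane-1-carboxylate (cis-fused, aryl exo)
Conditions: paraformaldehyde (5 equiv CH2O), Sn(OTf)2 (10 mol %), 4 Å MS, ClCH2CH2Cl, 0 → 23 °C
Reagents that add atoms: formaldehyde (charged as paraformaldehyde), C=O
Why: Sn(OTf)2 chelates the lactone and ester carbonyls on C1 and polarises the C1–C6 bond, so the carbonyl oxygen of formaldehyde attacks benzylic C6 from the side opposite the departing C1 (SN2-like, inversion) to give an O-alkylated oxocarbenium ion paired with the tin enolate of the lactone ester, which then forms the C–C bond by aldol-type attack on the CH2 carbon. The closest known reaction type is the Lewis-acid-catalysed formal [3+2] cycloaddition of aryl donor–acceptor cyclopropanes with aldehydes to 2-aryl tetrahydrofurans, here run with the smallest aldehyde and a lactone-tethered acceptor pair. The only ring closed is the oxolane, by a 5-(enolexo)-endo-trig attack of the enolate carbon on the oxocarbenium carbon, and because the new ring shares the C1–C5 bond with the γ-lactone it can only be cis-fused. C6 is set by inversion (6R in 7 becomes 6S in 8, endo aryl becomes exo aryl, trans to the C5–C4 bond), C5 is carried over untouched from the cyclopropane and the quaternary C1 is fixed by the cis ring fusion. The step needs cleavage of C1–C6 and not C1–C5, which the aryl donor secures, and capture before free ionisation of the benzylic carbon, which the non-nucleophilic triflate, the low temperature and the excess of formaldehyde should secure; the Z-derived endo-aryl substrate is chosen because the invertive pathway then leads directly to the required 2,3-trans oxolane.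

Step 8
Reactants: 8 methyl (1R,5R,6S)-6-[4-(allyloxy)-3-methoxyphenyl]-2-oxo-3,7-dioxabicyclo[3.3.0]octane-1-carboxylate
Product: 9 (1R,5R,6S)-6-[4-(allyloxy)-3-methoxyphenyl]-3,7-dioxabicyclo[3.3.0]octan-2-one
Conditions: LiCl (3 equiv), H2O (2 equiv), DMSO, 130 °C
Reagents that add atoms: none
Why: Krapcho dealkoxycarbonylation (chloride attacks the methyl group, the β-carbonyl carboxylate loses CO2 and the lactone enolate is protonated), where protonation at C1 can only give the cis-fused bicycle and so fixes this centre, the future oxolane C4, cis to the C5 arm.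

Step 9
Reactants: 10 4-bromo-2-methoxyphenol
Product: 11 1-(allyloxy)-4-bromo-2-methoxybenzene
Conditions: allyl bromide, K2CO3, DMF, 23 °C
Reagents that add atoms: allyl bromide, C=CCBr
Why: Williamson etherification of the phenoxide, as in step 1.

Step 10
Reactants: 11 1-(allyloxy)-4-bromo-2-methoxybenzene; 9 (1R,5R,6S)-6-[4-(allyloxy)-3-methoxyphenyl]-3,7-dioxabicyclo[3.3.0]octan-2-one
Product: 14 (S)-[4-(allyloxy)-3-methoxyphenyl]{(3R,4R,5S)-5-[4-(allyloxy)-3-methoxyphenyl]-4-(hydroxymethyl)oxolan-3-yl}methanol, via aryllithium 12 (not isolated), via hydroxy ketone 13 (not isolated)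
Conditions: 11, n-BuLi, THF, −78 °C; then 9, −78 °C; then MeOH, CeCl3·7H2O, NaBH4, −78 → −20 °C
Reagents that add atoms: none
Why: bromine–lithium exchange, addition of the aryllithium to the γ-lactone carbonyl to give a lithium lactolate that resists a second addition at −78 °C, and Luche-type borohydride reduction of the liberated aryl ketone in the same flask, where Felkin–Anh attack of hydride anti to the more substituted ring carbon (the one bearing CH2OH) and past the small hydrogen should set the new carbinol centre as S.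

Step 11
Reactants: 15 4-(allyloxy)benzaldehyde
Product: 16 (E)-3-[4-(allyloxy)phenyl]prop-2-enoic acid
Conditions: malonic acid, pyridine, piperidine (cat.), 100 °C
Reagents that add atoms: malonic acid, OC(=O)CC(O)=O
Why: Knoevenagel–Doebner condensation with decarboxylation should give the thermodynamically favoured E-cinnamic acid.

Step 12
Reactants: 14 (S)-[4-(allyloxy)-3-methoxyphenyl]{(3R,4R,5S)-5-[4-(allyloxy)-3-methoxyphenyl]-4-(hydroxymethyl)oxolan-3-yl}methanol; 16 (E)-3-[4-(allyloxy)phenyl]prop-2-enoic acid
Product: 17 {(2S,3R,4R)-2-[4-(allyloxy)-3-methoxyphenyl]-4-[(S)-[4-(allyloxy)-3-methoxyphenyl](hydroxy)methyl]oxolan-3-yl}methyl (E)-3-[4-(allyloxy)phenyl]prop-2-enoate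
Conditions: 16 (1.05 equiv), N,N'-diisopropylcarbodiimide, DMAP (cat.), CH2Cl2, −20 → 0 °C
Reagents that add atoms: none
Why: Steglich esterification with one equivalent of acid at low temperature should acylate the unhindered primary hydroxyl in preference to the hindered secondary benzylic one.

Step 13
Reactants: 17 {(2S,3R,4R)-2-[4-(allyloxy)-3-methoxyphenyl]-4-[(S)-[4-(allyloxy)-3-methoxyphenyl](hydroxy)methyl]oxolan-3-yl}methyl (E)-3-[4-(allyloxy)phenyl]prop-2-enoate
Product: 18 {(2S,3R,4R)-2-(4-hydroxy-3-methoxyphenyl)-4-[(S)-hydroxy(4-hydroxy-3-methoxyphenyl)methyl]oxolan-3-yl}methyl (E)-3-(4-hydroxyphenyl)prop-2-enoate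
Conditions: Pd(PPh3)4 (10 mol %), morpholine (10 equiv), THF, 23 °C, degassed
Reagents that add atoms: none
Why: Tsuji–Trost deallylation, in which zerovalent palladium ionises the three aryl allyl ethers and morpholine traps the allyl groups under neutral conditions that should leave the cinnamate ester, its E double bond and the acid-sensitive benzylic alcohol untouched.

Compound list
1 | vanillin | COc1cc(C=O)ccc1O | starting material
2 | 4-(allyloxy)-3-methoxybenzaldehyde | C=CCOc1ccc(C=O)cc1OC | intermediate
3 | methyl (Z)-3-[4-(allyloxy)-3-methoxyphenyl]prop-2-enoate | COC(=O)/C=C\c1ccc(OCC=C)c(OC)c1 | intermediate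
4 | (Z)-3-[4-(allyloxy)-3-methoxyphenyl]prop-2-en-1-ol | OC/C=C\c1ccc(OCC=C)c(OC)c1 | intermediate
5 | methyl (Z)-3-[4-(allyloxy)-3-methoxyphenyl]prop-2-en-1-yl propanedioate | COC(=O)CC(=O)OC/C=C\c1ccc(OCC=C)c(OC)c1 | intermediate
6 | methyl (Z)-3-[4-(allyloxy)-3-methoxyphenyl]prop-2-en-1-yl 2-diazopropanedioate | COC(=O)C(=[N+]=[N-])C(=O)OC/C=C\c1ccc(OCC=C)c(OC)c1 | intermediate
7 | methyl (1S,5R,6R)-6-[4-(allyloxy)-3-methoxyphenyl]-2-oxo-3-oxabicyclo[3.1.0]hexane-1-carboxylate (aryl endo) | O=C1[C@@]2(C(=O)OC)[C@@H](c3ccc(OCC=C)c(OC)c3)[C@H]2CO1 | intermediate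
8 | methyl (1R,5R,6S)-6-[4-(allyloxy)-3-methoxyphenyl]-2-oxo-3,7-dioxabicyclo[3.3.0]octane-1-carboxylate | O=C1[C@@]2(C(=O)OC)CO[C@H](c3ccc(OCC=C)c(OC)c3)[C@H]2CO1 | intermediate
9 | (1R,5R,6S)-6-[4-(allyloxy)-3-methoxyphenyl]-3,7-dioxabicyclo[3.3.0]octan-2-one | O=C1[C@H]2CO[C@H](c3ccc(OCC=C)c(OC)c3)[C@H]2CO1 | intermediate
10 | 4-bromo-2-methoxyphenol | COc1cc(Br)ccc1O | starting material
11 | 1-(allyloxy)-4-bromo-2-methoxybenzene | C=CCOc1ccc(Br)cc1OC | intermediate
12 | [4-(allyloxy)-3-methoxyphenyl]lithium (not isolated) | [Li]c1ccc(OCC=C)c(OC)c1 | intermediate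
13 | [4-(allyloxy)-3-methoxyphenyl]{(3R,4R,5S)-5-[4-(allyloxy)-3-methoxyphenyl]-4-(hydroxymethyl)oxolan-3-yl}methanone (not isolated; in equilibrium with its cyclic hemiketal) | O=C(c1ccc(OCC=C)c(OC)c1)[C@H]1CO[C@H](c2ccc(OCC=C)c(OC)c2)[C@H]1CO | intermediate
14 | (S)-[4-(allyloxy)-3-methoxyphenyl]{(3R,4R,5S)-5-[4-(allyloxy)-3-methoxyphenyl]-4-(hydroxymethyl)oxolan-3-yl}methanol | COc1cc([C@@H](O)[C@H]2CO[C@H](c3ccc(OCC=C)c(OC)c3)[C@H]2CO)ccc1OCC=C | intermediate
15 | 4-(allyloxy)benzaldehyde | C=CCOc1ccc(C=O)cc1 | starting material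
16 | (E)-3-[4-(allyloxy)phenyl]prop-2-enoic acid | OC(=O)/C=C/c1ccc(OCC=C)cc1 | intermediate
17 | {(2S,3R,4R)-2-[4-(allyloxy)-3-methoxyphenyl]-4-[(S)-[4-(allyloxy)-3-methoxyphenyl](hydroxy)methyl]oxolan-3-yl}methyl (E)-3-[4-(allyloxy)phenyl]prop-2-enoate | COc1cc([C@@H](O)[C@H]2CO[C@H](c3ccc(OCC=C)c(OC)c3)[C@H]2COC(=O)/C=C/c2ccc(OCC=C)cc2)ccc1OCC=C | intermediate
18 | {(2S,3R,4R)-2-(4-hydroxy-3-methoxyphenyl)-4-[(S)-hydroxy(4-hydroxy-3-methoxyphenyl)methyl]oxolan-3-yl}methyl (E)-3-(4-hydroxyphenyl)prop-2-enoate | COc1cc([C@@H](O)[C@H]2CO[C@H](c3ccc(O)c(OC)c3)[C@H]2COC(=O)/C=C/c2ccc(O)cc2)ccc1O | target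

Total step count: 13
Longest linear sequence: 11 steps (steps 1 to 8, then 10, 12 and 13)

Steps most likely to fail

Step 7. The electron-rich benzylic carbon may ionise before formaldehyde captures it, which would erode the invertive stereochemical course at C6. The Lewis acid may also consume formaldehyde by polymerisation or by hydroxymethylation of the arene. The fallback sets out from 7 and comes back at 8, forming the same two bonds under base. The allyl ether of 7 is removed (Pd(PPh3)4, morpholine, THF) to give the free phenol methyl (1S,5R,6R)-6-(4-hydroxy-3-methoxyphenyl)-2-oxo-3-oxabicyclo[3.1.0]hexane-1-carboxylate F1. With DBU and paraformaldehyde in MeCN at 0 °C its phenoxide should push open the C1–C6 bond to a para-quinone methide that carries the lactone-ester enolate. Reversible aldol addition of the enolate to formaldehyde, then 5-exo-trig oxa-1,6-addition of the new alkoxide to the quinone methide, should give methyl (1R,5R,6S)-6-(4-hydroxy-3-methoxyphenyl)-2-oxo-3,7-dioxabicyclo[3.3.0]octane-1-carboxylate F2. Here C6 is set in the ring closure, with the aryl group expected on the convex face. Re-allylation (allyl bromide, K2CO3, DMF) returns to 8.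

Step 6. Face discrimination by the chiral dirhodium carboxylate may be modest for an acceptor/acceptor carbene, and the carbene may react elsewhere. The fallback sets out from 4 and comes back at 7, using intermolecular copper catalysis. Silylation (t-BuMe2SiCl, imidazole, CH2Cl2) gives tert-butyl{[(Z)-3-(4-(allyloxy)-3-methoxyphenyl)prop-2-en-1-yl]oxy}dimethylsilane F3. Cyclopropanation with the phenyliodonium ylide of dimethyl malonate, PhI=C(CO2Me)2, under [Cu(MeCN)4]PF6 and a chiral side-armed bis(oxazoline) ligand proceeds through a monovalent copper carbene in a concerted way, so the Z geometry is kept. It should give dimethyl (2R,3R)-2-[4-(allyloxy)-3-methoxyphenyl]-3-{[(tert-butyldimethylsilyl)oxy]methyl}cyclopropane-1,1-dicarboxylate F4. Bu4NF in THF at 0 °C removes the silyl group, and the liberated alkoxide lactonises onto the cis ester to give 7.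

Step 10. Hydride delivery to ketone 13 may show poor facial selectivity, and the centre next to the ketone may epimerise in the basic one-pot medium. The fallback sets out from 13 and comes back at 14, replacing substrate control by catalyst control. The aryllithium addition is quenched with aqueous NH4Cl at −78 °C and 13 is isolated. It is then reduced by Noyori-type asymmetric transfer hydrogenation (RuCl[(S,S)-TsDPEN](p-cymene), HCO2H/Et3N 5:2, 23 °C), which by analogy with aryl alkyl ketones should deliver the S carbinol of 14 under slightly acidic conditions.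

Further compounds
F1 | step 7 | methyl (1S,5R,6R)-6-(4-hydroxy-3-methoxyphenyl)-2-oxo-3-oxabicyclo[3.1.0]hexane-1-carboxylate | O=C1[C@@]2(C(=O)OC)[C@@H](c3ccc(O)c(OC)c3)[C@H]2CO1
F2 | step 7 | methyl (1R,5R,6S)-6-(4-hydroxy-3-methoxyphenyl)-2-oxo-3,7-dioxabicyclo[3.3.0]octane-1-carboxylate | O=C1[C@@]2(C(=O)OC)CO[C@H](c3ccc(O)c(OC)c3)[C@H]2CO1
F3 | step 6 | tert-butyl{[(Z)-3-(4-(allyloxy)-3-methoxyphenyl)prop-2-en-1-yl]oxy}dimethylsilane | C=CCOc1ccc(/C=C\CO[Si](C)(C)C(C)(C)C)cc1OC
F4 | step 6 | dimethyl (2R,3R)-2-[4-(allyloxy)-3-methoxyphenyl]-3-{[(tert-butyldimethylsilyl)oxy]methyl}cyclopropane-1,1-dicarboxylate | COC(=O)C1(C(=O)OC)[C@@H](c2ccc(OCC=C)c(OC)c2)[C@H]1CO[Si](C)(C)C(C)(C)C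
F0 | step 10 | none | none
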